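**Retrosynthetic overview**
- Oxonane (last ring): the C6–C7 bond is cut to an S-ethyl thioester and a 2-bromoalkene, and closed by nickel electrocatalysis directly at the enone oxidation level.
- Side chains: C8–C9 comes from Sakurai allylation of a C9 methyl acetal. C4–C5 comes from a chelation-controlled thioacetate Mukaiyama aldol on a C4 aldehyde.
- Oxepane (third ring): O–C16 comes from hydroboration of the isopropenyl group, then triflate etherification by the C3 alcohol. C12 and C11 come from convex-face hydroboration, oxidation and reduction of a C11=C12 alkene.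
- Tetrahydrofuran (second ring): photochemical ring expansion of a methoxyketene-derived cyclobutanone gives a C2/C9 bis-acetal. C2–C3 comes from an L-lactic acid dioxolanone silyl ketene acetal.
- Cyclohexane (first ring): cyclobutane fragmentation of (+)-nopinone, then methylation and desaturation, gives a 1-methyl-5-isopropenylcyclohexa-1,3-diene.

Assumption: (+)-nopinone (made from (−)-β-pinene) and L-lactic acid are taken as the commercial chiral starting materials. Atom labels C1–C20 follow asbestinin numbering (C2–O–C9 tetrahydrofuran, C3–O–C16 oxepane, C4 octanoate, C6 ketone, C11 acetate, C12 methyl).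

**Step 1**
Reactants: 1 (1R,5S)-(+)-nopinone
Product: 2 (S)-4-(prop-1-en-2-yl)cyclohex-1-en-1-yl acetate
Conditions: Zn(OAc)2, BF3·OEt2, Ac2O, 0 °C to rt
Reagents that add atoms: acetic anhydride, CC(=O)OC(C)=O
Why: Lewis-acid cyclobutane fragmentation of the cyclobutyl ketone gives a tertiary cation that loses a proton to form the isopropenyl group and an enolate that is trapped as the acetate; C14 is the untouched C5 of nopinone, and the enol acetate position (C11=C12) keeps the ring desymmetrised.

**Step 2**
Reactants: 2 (S)-4-(prop-1-en-2-yl)cyclohex-1-en-1-yl acetate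
Product: 4 (4S)-2-methyl-4-(prop-1-en-2-yl)cyclohexan-1-one (C12 epimers), via lithium (S)-4-(prop-1-en-2-yl)cyclohex-1-en-1-olate 3 (not isolated)
Conditions: MeLi (2.1 equiv), DME, 0 °C; MeI, −40 to 0 °C
Reagents that add atoms: methyl iodide, CI
Why: Regiospecific enolate generation from an enol acetate followed by SN2 methylation puts the methyl group on C12 only; the C12 configuration does not matter here because it is planarised in step 4.

**Step 3**
Reactants: 4 (4S)-2-methyl-4-(prop-1-en-2-yl)cyclohexan-1-one
Product: 6 (4R)-6-methyl-4-(prop-1-en-2-yl)cyclohex-2-en-1-one (C12 epimers), via kinetic C10=C11 lithium enolate 5 (not isolated)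
Conditions: LDA, THF, −78 °C; PhS(Cl)=N-t-Bu, −78 °C
Reagents that add atoms: none
Why: Kinetic deprotonation at the unsubstituted CH2 (C10) followed by Mukaiyama dehydrogenation (S-attack on the sulfinimidoyl chloride, then syn-elimination) places the double bond at C10=C1 without touching C14.

**Step 4**
Reactants: 6 (4R)-6-methyl-4-(prop-1-en-2-yl)cyclohex-2-en-1-one
Product: 8 (4R)-2-methyl-4-(prop-1-en-2-yl)cyclohexa-1,5-dien-1-yl triflate, via cross-conjugated lithium dienolate 7 (not isolated)
Conditions: LDA, THF, −78 °C; PhNTf2, −78 to 0 °C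
Reagents that add atoms: N-phenylbis(trifluoromethanesulfonimide), O=S(=O)(N(c1ccccc1)S(=O)(=O)C(F)(F)F)C(F)(F)F
Why: Kinetic α′-deprotonation of the enone (C12–H is the only α′ proton) and O-triflation of the dienolate fix the C11=C12 double bond regiospecifically.

**Step 5**
Reactants: 8 (4R)-2-methyl-4-(prop-1-en-2-yl)cyclohexa-1,5-dien-1-yl triflate
Product: 9 (5R)-1-methyl-5-(prop-1-en-2-yl)cyclohexa-1,3-diene
Conditions: Pd(OAc)2 (5 mol %), PPh3, HCO2H, n-Bu3N, DMF, 50 °C
Reagents that add atoms: none
Why: Palladium-catalysed formate hydrogenolysis of a vinyl triflate replaces OTf by H with retention of the diene, and C14 is not involved.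

**Step 6**
Reactants: 9 (5R)-1-methyl-5-(prop-1-en-2-yl)cyclohexa-1,3-diene; 10 methoxyacetyl chloride
Product: 11 8-methoxy-3-methyl-5-(prop-1-en-2-yl)bicyclo[4.2.0]oct-2-en-7-one (cis-fused, four-membered ring anti to the isopropenyl group, OMe epimers)
Conditions: Et3N, hexane, reflux, slow addition of 10
Reagents that add atoms: none
Why: In this thermal ketene–diene [2+2] cycloaddition the less substituted C1=C10 bond reacts, the ketene carbonyl carbon bonds to the diene terminus C1, and approach anti to the C14 isopropenyl group sets C1 and C10 (cis fusion).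

**Step 7**
Reactants: 11 8-methoxy-3-methyl-5-(prop-1-en-2-yl)bicyclo[4.2.0]oct-2-en-7-one
Product: 13 3-methoxy-5-methyl-7-(prop-1-en-2-yl)-1,3,3a,6,7,7a-hexahydroisobenzofuran-1-yl acetate (C2-OAc/C9-OMe bis-acetal, anomer mixture), via 2-oxacarbene 12 (not isolated)
Conditions: hν (medium-pressure Hg lamp, Pyrex, λ > 290 nm), AcOH, CH2Cl2, rt
Reagents that add atoms: acetic acid, CC(=O)O
Why: In this photochemical cyclobutanone ring expansion, Norrish type I cleavage occurs toward the methoxy-bearing carbon and rebonding through oxygen forms the C9–O bond of the tetrahydrofuran; O–H insertion of the oxacarbene into acetic acid then gives two differentiated acetals, with C1, C10 and C14 untouched.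

**Step 8**
Reactants: 14 (S)-lactic acid; 15 pivalaldehyde
Product: 16 (2S,5S)-2-tert-butyl-5-methyl-1,3-dioxolan-4-one
Conditions: p-TsOH (cat.), pentane, Dean–Stark; recrystallisation at −78 °C
Reagents that add atoms: none
Why: Acid-catalysed acetalisation gives mainly the cis isomer, which is purified by crystallisation; the new acetal centre is set by the lactic acid stereocentre (self-regeneration of stereocentres).

**Step 9**
Reactants: 16 (2S,5S)-2-tert-butyl-5-methyl-1,3-dioxolan-4-one
Product: 18 (S)-2-tert-butyl-5-methyl-4-(trimethylsilyloxy)-1,3-dioxole, via lithium enolate 17 (not isolated)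
Conditions: LDA, THF, −78 °C; TMSCl
Reagents that add atoms: chlorotrimethylsilane, C[Si](C)(C)Cl
Why: Enolisation and O-silylation give the silyl ketene acetal; the lactate carbon is planar but the tert-butyl acetal centre stores its chirality.

**Step 10**
Reactants: 13 C2-OAc/C9-OMe bis-acetal; 18 (S)-2-tert-butyl-5-methyl-4-(trimethylsilyloxy)-1,3-dioxole
Product: 20 methyl 2-hydroxy-2-[3-methoxy-5-methyl-7-(prop-1-en-2-yl)-1,3,3a,6,7,7a-hexahydroisobenzofuran-1-yl]propanoate (C1, C2, C3, C10, C14 as in the target, C9 anomers), via C2-dioxolanone adduct 19 (not isolated)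
Conditions: TMSOTf (20 mol %), CH2Cl2, −78 °C; then K2CO3 (cat.), MeOH, 0 °C
Reagents that add atoms: methanol, CO
Why: TMSOTf ionises the acetate (a better leaving group than OMe) to the C2 oxocarbenium ion; in a Mukaiyama-type addition the ketene acetal attacks it from the convex face anti to C14 (sets C2) and through its own face anti to tert-butyl (regenerates the lactic acid centre as C3), and methoxide then opens the acylal to the hydroxy ester.

**Step 11**
Reactants: 20 C3-hydroxy methyl ester
Product: 22 C16-primary alcohol (C15 as in the target), via B-alkyl-9-BBN 21 (not isolated)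
Conditions: 9-BBN, THF, 0 °C to rt; H2O2, aq NaOH, 0 °C
Reagents that add atoms: hydrogen peroxide, OO
Why: In this chemoselective anti-Markovnikov hydroboration–oxidation, 9-BBN takes the 1,1-disubstituted alkene far faster than the trisubstituted C11=C12; in the rotamer with H14 eclipsing the C=CH2 bond it adds anti to the branched C1 side, which sets C15.

**Step 12**
Reactants: 22 C16-primary alcohol
Product: 24 tricyclic oxepane methyl ester (C3–O–C16 closed), via primary triflate 23 (not isolated)
Conditions: Tf2O, 2,6-lutidine, CH2Cl2, −78 to 0 °C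
Reagents that add atoms: none
Why: The primary alcohol is triflated selectively and the tertiary C3 alcohol displaces it in an intramolecular Williamson-type SN2 reaction; the trans-diequatorial C1/C14 side chains are well placed for seven-membered ring closure, and no stereocentre is touched.

**Step 13**
Reactants: 24 tricyclic oxepane methyl ester
Product: 26 C11 ketone (C12 as in the target), via C11-alkylborane 25 (not isolated)
Conditions: BH3·THF, THF, 0 °C; then NMO, TPAP (5 mol %), 4 Å MS, CH2Cl2, rt
Reagents that add atoms: N-methylmorpholine N-oxide, C[N+]1([O-])CCOCC1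
Why: Syn hydroboration puts boron on the less substituted C11 and comes from the convex face opposite the tetrahydrofuran, so H is delivered to C12 from that face and the methyl group ends on the concave face (sets C12); TPAP/NMO then oxidises the C–B bond directly to the ketone under non-epimerising conditions.

**Step 14**
Reactants: 26 C11 ketone
Product: 27 C11-hydroxy C4-aldehyde
Conditions: DIBAL-H (2.2 equiv), CH2Cl2, −78 °C; Rochelle salt
Reagents that add atoms: none
Why: Hydride attacks the ketone from the convex face, anti to the C12 methyl group and the tetrahydrofuran, which sets C11 with the OH cis to C9 and to the methyl group; the α-alkoxy ester stops at the chelated aluminium hemiacetal and gives the aldehyde on work-up.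

**Step 15**
Reactants: 27 C11-hydroxy C4-aldehyde
Product: 28 C11-acetoxy C4-aldehyde
Conditions: Ac2O, DMAP (cat.), pyridine, CH2Cl2, 0 °C to rt
Reagents that add atoms: acetic anhydride, CC(=O)OC(C)=O
Why: DMAP-catalysed acetylation acts on the only free hydroxyl group, and the aldehyde has no α-hydrogen and cannot enolise.

**Step 16**
Reactants: 29 S-ethyl thioacetate
Product: 31 1-(ethylsulfanyl)-1-(trimethylsilyloxy)ethene, via lithium thioester enolate 30 (not isolated)
Conditions: LDA, THF, −78 °C; TMSCl
Reagents that add atoms: chlorotrimethylsilane, C[Si](C)(C)Cl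
Why: Enolisation and O-silylation give the silyl ketene thioacetal, with no stereocentre involved.

**Step 17**
Reactants: 28 C11-acetoxy C4-aldehyde; 31 1-(ethylsulfanyl)-1-(trimethylsilyloxy)ethene
Product: 32 C4-hydroxy S-ethyl thioester
Conditions: MgBr2·OEt2 (3 equiv), CH2Cl2, −78 to −30 °C; aq citric acid
Reagents that add atoms: none
Why: In this chelation-controlled Mukaiyama aldol, magnesium ties the aldehyde oxygen to the oxepane oxygen on C3 and the nucleophile enters from the side of the C3 methyl group rather than the C2 ring, which gives the (4R) carbinol of the target.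

**Step 18**
Reactants: 32 C4-hydroxy S-ethyl thioester
Product: 33 C4-octanoate S-ethyl thioester
Conditions: n-C7H15COCl, pyridine, DMAP (cat.), CH2Cl2, 0 °C
Reagents that add atoms: octanoyl chloride, CCCCCCCC(=O)Cl
Why: This is O-acylation of the only free alcohol, and the weak base at low temperature avoids E1cB loss of the β-acyloxy group.

**Step 19**
Reactants: 33 C4-octanoate S-ethyl thioester; 34 (2-bromoallyl)trimethylsilane
Product: 35 C9-(2-bromoallyl) seco compound
Conditions: TMSOTf (30 mol %), MeCN/CH2Cl2, −40 °C
Reagents that add atoms: none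
Why: In this Hosomi–Sakurai allylation of the C9 oxocarbenium ion, the concave face is blocked by the cyclohexane ring and by participation of the cis C11 acetate, so C8 enters from the convex face (sets C9, cis to the C2 substituent).

**Step 20**
Reactants: 35 C9-(2-bromoallyl) seco compound
Product: 36 asbestinin 16
Conditions: undivided cell, Zn(+)/Ni foam(−), NiBr2·dme (20 mol %), dtbbpy (24 mol %), n-Bu4NBF4, DMA, 2 mM (syringe pump, 10 h), −1.2 V vs Ag/AgCl, rt
Reagents that add atoms: none
Why: Proposed new method: cathodically generated (dtbbpy)Ni(0) inserts into the alkenyl C–Br bond, one-electron reduction gives alkenyl–Ni(I), this adds intramolecularly to the C(acyl)–S bond while thiophilic Zn2+ from the anode removes the thiolate, and the acyl(alkenyl)Ni(III) reductively eliminates to form C6–C7 and close the oxonane directly as the α-methylene ketone; holding the potential at the Ni(II)/Ni(0) couple keeps it well positive of enone reduction, the cis-2,9-disubstituted tetrahydrofuran and the oxepane pre-organise the chain ends, and no stereocentre is formed or touched; the closest known reaction types are nickel-catalysed reductive cross-electrophile ketone synthesis from organic halides and thioesters, electrochemical nickel cross-electrophile coupling, and Ni/Cr alkenyl halide–aldehyde closure of this ring size, none of which has been shown for an intramolecular alkenyl bromide/thioester pair or for a medium ring.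

**Compound list**
1 | (1R,5S)-(+)-nopinone | CC1(C)[C@H]2CCC(=O)[C@@H]1C2 | starting material
2 | (S)-4-(prop-1-en-2-yl)cyclohex-1-en-1-yl acetate | C=C(C)[C@@H]1CC=C(OC(C)=O)CC1 | intermediate
3 | lithium (S)-4-(prop-1-en-2-yl)cyclohex-1-en-1-olate | C=C(C)[C@@H]1CC=C([O-])CC1.[Li+] | intermediate
4 | (4S)-2-methyl-4-(prop-1-en-2-yl)cyclohexan-1-one (C12 epimers) | C=C(C)[C@@H]1CC(C)C(=O)CC1 | intermediate
5 | kinetic C10=C11 lithium enolate of 4 | C=C(C)[C@@H]1CC(C)C([O-])=CC1.[Li+] | intermediate
6 | (4R)-6-methyl-4-(prop-1-en-2-yl)cyclohex-2-en-1-one (C12 epimers) | C=C(C)[C@@H]1CC(C)C(=O)C=C1 | intermediate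
7 | cross-conjugated lithium dienolate of 6 | C=C(C)[C@@H]1CC(C)=C([O-])C=C1.[Li+] | intermediate
8 | (4R)-2-methyl-4-(prop-1-en-2-yl)cyclohexa-1,5-dien-1-yl triflate | C=C(C)[C@@H]1CC(C)=C(OS(=O)(=O)C(F)(F)F)C=C1 | intermediate
9 | (5R)-1-methyl-5-(prop-1-en-2-yl)cyclohexa-1,3-diene | C=C(C)[C@@H]1CC(C)=CC=C1 | intermediate
10 | methoxyacetyl chloride | COCC(=O)Cl | starting material
11 | 8-methoxy-3-methyl-5-(prop-1-en-2-yl)bicyclo[4.2.0]oct-2-en-7-one (cis-fused, anti to isopropenyl, OMe epimers) | COC1C(=O)[C@H]2[C@@H](CC(C)=C[C@H]21)C(C)=C | intermediate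
12 | 2-oxacarbene (carbene at C2, oxygen bonded to C9) | COC1O[C][C@H]2[C@@H](CC(C)=C[C@H]21)C(C)=C | intermediate
13 | 3-methoxy-5-methyl-7-(prop-1-en-2-yl)-1,3,3a,6,7,7a-hexahydroisobenzofuran-1-yl acetate (anomers) | COC1OC(OC(C)=O)[C@H]2[C@@H](CC(C)=C[C@H]21)C(C)=C | intermediate
14 | (S)-lactic acid | C[C@H](O)C(=O)O | starting material
15 | pivalaldehyde | CC(C)(C)C=O | starting material
16 | (2S,5S)-2-tert-butyl-5-methyl-1,3-dioxolan-4-one | C[C@@H]1O[C@H](C(C)(C)C)OC1=O | intermediate
17 | lithium enolate of 16 | CC1=C([O-])O[C@@H](C(C)(C)C)O1.[Li+] | intermediate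
18 | (S)-2-tert-butyl-5-methyl-4-(trimethylsilyloxy)-1,3-dioxole | CC1=C(O[Si](C)(C)C)O[C@@H](C(C)(C)C)O1 | intermediate
19 | C2-dioxolanone adduct (new C–C bond trans to tert-butyl, C9 anomers) | COC1O[C@H]([C@@]3(C)O[C@H](C(C)(C)C)OC3=O)[C@H]2[C@@H](CC(C)=C[C@H]21)C(C)=C | intermediate
20 | C3-hydroxy methyl ester | COC1O[C@H]([C@@](C)(O)C(=O)OC)[C@H]2[C@@H](CC(C)=C[C@H]21)C(C)=C | intermediate
21 | B-(C16-alkyl)-9-BBN | COC1O[C@H]([C@@](C)(O)C(=O)OC)[C@H]2[C@@H](CC(C)=C[C@H]21)[C@@H](C)CB3C4CCCC3CCC4 | intermediate
22 | C16-primary alcohol | COC1O[C@H]([C@@](C)(O)C(=O)OC)[C@H]2[C@@H](CC(C)=C[C@H]21)[C@@H](C)CO | intermediate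
23 | C16 primary triflate | COC1O[C@H]([C@@](C)(O)C(=O)OC)[C@H]2[C@@H](CC(C)=C[C@H]21)[C@@H](C)COS(=O)(=O)C(F)(F)F | intermediate
24 | tricyclic oxepane methyl ester (C11=C12 alkene) | COC1O[C@H]2[C@H]3[C@@H](CC(C)=C[C@H]31)[C@@H](C)CO[C@@]2(C)C(=O)OC | intermediate
25 | C11-alkylborane (boron on the convex face) | COC1O[C@H]2[C@H]3[C@@H](C[C@@H](C)[C@H](B)[C@H]31)[C@@H](C)CO[C@@]2(C)C(=O)OC | intermediate
26 | C11 ketone methyl ester | COC1O[C@H]2[C@H]3[C@@H](C[C@@H](C)C(=O)[C@H]31)[C@@H](C)CO[C@@]2(C)C(=O)OC | intermediate
27 | C11-hydroxy C4-aldehyde | COC1O[C@H]2[C@H]3[C@@H](C[C@@H](C)[C@@H](O)[C@H]31)[C@@H](C)CO[C@@]2(C)C=O | intermediate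
28 | C11-acetoxy C4-aldehyde | COC1O[C@H]2[C@H]3[C@@H](C[C@@H](C)[C@@H](OC(C)=O)[C@H]31)[C@@H](C)CO[C@@]2(C)C=O | intermediate
29 | S-ethyl thioacetate | CCSC(C)=O | starting material
30 | lithium enolate of 29 | C=C([O-])SCC.[Li+] | intermediate
31 | 1-(ethylsulfanyl)-1-(trimethylsilyloxy)ethene | C=C(O[Si](C)(C)C)SCC | intermediate
32 | C4-hydroxy S-ethyl thioester | COC1O[C@H]2[C@H]3[C@@H](C[C@@H](C)[C@@H](OC(C)=O)[C@H]31)[C@@H](C)CO[C@@]2(C)[C@H](O)CC(=O)SCC | intermediate
33 | C4-octanoate S-ethyl thioester | COC1O[C@H]2[C@H]3[C@@H](C[C@@H](C)[C@@H](OC(C)=O)[C@H]31)[C@@H](C)CO[C@@]2(C)[C@H](OC(=O)CCCCCCC)CC(=O)SCC | intermediate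
34 | (2-bromoallyl)trimethylsilane | C=C(Br)C[Si](C)(C)C | starting material
35 | C9-(2-bromoallyl) seco compound | C=C(Br)C[C@@H]1O[C@H]2[C@H]3[C@@H](C[C@@H](C)[C@@H](OC(C)=O)[C@H]31)[C@@H](C)CO[C@@]2(C)[C@H](OC(=O)CCCCCCC)CC(=O)SCC | intermediate
36 | asbestinin 16 | C=C1C[C@@H]2O[C@H]3[C@H]4[C@@H](C[C@@H](C)[C@@H](OC(C)=O)[C@H]42)[C@@H](C)CO[C@@]3(C)[C@H](OC(=O)CCCCCCC)CC1=O | target

**Step count**
Total step count: 20.
Longest linear sequence: 17 (steps 1–7, 10–15, 17–20).

**Steps most likely to fail**

Step 7 (photochemical ring expansion). Cycloreversion, decarbonylation and capture of the carbene by the two alkenes compete with O–H insertion. The fallback replaces the photochemistry by an oxidative oxygen insertion. It sets out from 11. Baeyer–Villiger oxidation with basic hydrogen peroxide gives the methoxy lactone F1; the methoxy-bearing carbon migrates and the alkenes are untouched. DIBAL-H at −78 °C then gives the lactol F2, and acetylation (Ac2O, pyridine) returns to the route at 13.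

Step 10 (C2–C3 coupling). A quaternary carbon is formed next to a branched ring carbon, and ionisation must be selective for the acetate. The fallback reverses the polarity at C2. It sets out from 13. PhSH/BF3·OEt2 at −78 °C gives the C2 phenylthio acetal F3. Reductive lithiation with lithium di-tert-butylbiphenylide gives the 2-lithiotetrahydrofuran F4. This adds to the keto group of methyl pyruvate and returns to the route at 20. C3 is then set only by substrate control, and the epimers are separated by chromatography.

Step 20 (new electrochemical acyl–alkenyl closure). The S-ethyl thioester may be too slow toward nickel, and protodebromination or oligomerisation may take over. The fallback uses known chemistry and a different bond-forming event, carbonyl addition followed by oxidation. It sets out from 35. Fukuyama reduction (Et3SiH, Pd/C, acetone) gives the C6 aldehyde F5. Nozaki–Hiyama–Kishi cyclisation (CrCl2, cat. NiCl2, DMSO/DMF, high dilution) gives the C6 allylic alcohol F6. Dess–Martin oxidation then arrives at 36.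

**Further compounds**
F1 | step 7 | methoxy lactone (C2 lactone carbonyl, C9-OMe acetal) | COC1OC(=O)[C@H]2[C@@H](CC(C)=C[C@H]21)C(C)=C
F2 | step 7 | lactol (C2-OH, C9-OMe) | COC1OC(O)[C@H]2[C@@H](CC(C)=C[C@H]21)C(C)=C
F3 | step 10 | C2 phenylthio acetal | COC1OC(Sc3ccccc3)[C@H]2[C@@H](CC(C)=C[C@H]21)C(C)=C
F4 | step 10 | 2-lithiotetrahydrofuran (C2–Li) | COC1OC([Li])[C@H]2[C@@H](CC(C)=C[C@H]21)C(C)=C
F5 | step 20 | C6 aldehyde | C=C(Br)C[C@@H]1O[C@H]2[C@H]3[C@@H](C[C@@H](C)[C@@H](OC(C)=O)[C@H]31)[C@@H](C)CO[C@@]2(C)[C@H](OC(=O)CCCCCCC)CC=O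
F6 | step 20 | C6 allylic alcohol (C6 epimers) | C=C1C[C@@H]2O[C@H]3[C@H]4[C@@H](C[C@@H](C)[C@@H](OC(C)=O)[C@H]42)[C@@H](C)CO[C@@]3(C)[C@H](OC(=O)CCCCCCC)CC1O
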